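**Assumption:** the C2 ester is the angelate (Z) as written in the SMILES, and commercial (R)-(−)-linalool of high enantiomeric purity is used. Labdane numbering is used throughout (ring A = C1–C5, C10; ring B = C5–C10; chain C11–C16 on C9; C17 on C8; C18/C19 on C4; C20 on C10).

## Analysis of the target

The target is a normal-series labdane: a trans-decalin with a trisubstituted C7=C8 alkene in ring B, an angular acetoxymethyl group (C20) on the quaternary C10, and a C11–C16 chain on C9 that ends in a tertiary vinyl carbinol (C13). It has six stereocentres: C2 (R, 2α-angelate, equatorial), C3 (S, 3α-OH, axial and neopentyl), C5 (R, α-H), C9 (S, α-H, chain β and equatorial), C10 (S, C20 β and axial) and C13 (R). C5, C9 and C10 form one contiguous array around C10; C2/C3 are a cis-diol with only the equatorial oxygen acylated; C13 is separated from the ring by two methylenes and cannot be set by relay. Read as a chain, C15–C14–C13(C16)–C12–C11–C9=C8(C17)–C7–C6–C5=C10(C20)–C1–C2–C3=C4(C18,C19) is an intact head-to-tail tetraprenyl chain. The molecule is thus an oxidised (R)-geranyllinalool in which only the bonds C4–C5 and C9–C10 are missing, and its C7–C9/C11–C17 half is (R)-linalool itself. That is the feature the plan is built on. Sensitive groups are the angelate (Z to E isomerisation, migration to the cis C3 hydroxyl), the tertiary allylic alcohol (ionisation in acid, capture of any C8 cation to an 8,13-ether) and the C7=C8 alkene (acid moves it to the 8(9) or 8(17) position). The hard parts are the quaternary C10 with an oxidised substituent between two stereocentres, the exact position of the ring-B alkene, the axial C3 hydroxyl next to the equatorial C2 ester, and C13.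

## Retrosynthetic reasoning

**Ester bonds C20–O and C2–O.** The target 24 is cut back to alcohol 23, silyl ether 22 and diol 21. Both acyl groups go on last because the angelate tolerates neither strong base nor hydride. In 21 the equatorial C2 hydroxyl is the only reactive one (C3 is axial and neopentyl, C13 tertiary, C20 silylated), so no extra protecting group is needed.

**C2–O bond and the C3 configuration.** Diol 21 comes from ketol 20, which comes from ketone 18 and this from alcohol 17. The C3 carbonyl does two jobs: its enolate accepts oxygen at C2 from the open α face, and its reduction from the β side turns the equatorial 3β-oxygen of 17 into the axial 3α-hydroxyl.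

**Bonds C4–C5 and C9–C10 (key disconnection).** Bicycle 17 is cut to the acyclic epoxide 16. Cutting here and nowhere else returns the molecule to its tetraprenyl chain: both rings, the quaternary C10 and the C5/C9/C10 array fall away together, leaving one stereocentre (C3 of the epoxide) that relays to all three. A sulfonyl group on C7 of 16 is a leaving radical, so the cascade must end with the alkene at C7=C8. The forward reaction is a radical epoxypolyene bicyclisation; a cationic version is excluded by the free C13 hydroxyl.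

**C3–O bond of the epoxide.** Epoxide 16 comes from tetraene 15 by catalytic asymmetric epoxidation. The sulfone on C7 deactivates C8=C9 and the allylic silyl ether on C20 deactivates C5=C10, so the C3=C4 alkene is the one that reacts.

**C6–C7 bond.** Tetraene 15 is cut into allyl sulfone 4 and allylic bromide 13. This is the classical sulfone union of two prenyl units; here the sulfone is kept because the key step needs it.

**Sulfone 4 from the chiral pool.** Sulfone 4 comes from chloride 3, diol 2 and (R)-linalool 1 by functionalising the E methyl group. C13 is bought, not made.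

**C1–C10 bond and the C5=C10 geometry.** Bromide 13 comes from alcohol 12 and enoate 11, and 11 from ynoate 7 and bromide 8 by syn carbocupration. This places C1 trans to C6 and carries the C20 oxygen from the start; 7 comes from silyl ether 5.

## Alternatives that were turned down

**Alternative 1:** the textbook route. Ring A is disconnected by a Robinson annulation to a Wieland–Miescher-type enedione with an angular benzyloxymethyl group, A1. The forward sequence would be: deconjugative gem-dimethylation at C4, trans-fusion by hydrogenation, C9 ketone to C8 methyl and Δ7, chain on C9, then C2/C3 oxygenation. It was turned down because no step does more than one job. Each of C4, C5, C8/C9 and C2/C3 needs its own sequence (well over twenty steps). C13 would arise from vinyl addition to a methyl ketone five bonds from the nearest stereocentre, without control.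

**Alternative 2:** ring B by an intermolecular Diels–Alder reaction (bonds C5–C6 and C9–C10). The partners would be the linalool-derived diene A2 and the ring-A enal A3, whose formyl group is the later C20. It looks convergent and would set Δ7 directly. It was turned down on mechanism: suprafacial addition across the cyclic dienophile C5=C10 must give the cis-fused decalin, and C5 has no adjacent carbonyl through which to epimerise. In addition, the dienophile is trisubstituted with a quaternary C4 next to the reacting carbon, and the 1-alkyl-2-methyl diene gives conflicting regiochemical preferences.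

**Alternative 3:** the polar biomimetic cyclisation, a Lewis-acid epoxide-initiated cation–olefin bicyclisation of the 20-acetoxy epoxygeranyllinalool A4. It makes the same bonds as the chosen route. It was turned down on structure: the C8 cation formed last sits six atoms from the free C13 hydroxyl and would close to the 8,13-ether A5 (manoyl-oxide type), or lose a proton unselectively to the 7-, 8(17)- and 8(9)-alkenes. The allylic C20 acetate also deactivates C5=C10 towards cations and can itself ionise. Protecting C13 and adding a cation-stabilising terminator would cost the steps the cyclisation saves.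

Key step: step 10

## Route

Step 1
Reactants: 1 (R)-(−)-linalool [(3R)-3,7-dimethylocta-1,6-dien-3-ol]
Product: 2 (2E,6R)-2,6-dimethylocta-2,7-diene-1,6-diol
Conditions: SeO2 (cat.), t-BuOOH, salicylic acid (cat.), CH2Cl2, 0 °C to rt
Reagents that add atoms: tert-butyl hydroperoxide, CC(C)(C)OO (oxygen delivered through catalytic selenium dioxide, O=[Se]=O)
Why: SeO2 allylic oxidation (ene reaction, then 2,3-sigmatropic shift) is selective for the E methyl group of a trisubstituted alkene; the vinyl carbinol has no allylic hydrogen and C13 is untouched.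

Step 2
Reactants: 2 (2E,6R)-2,6-dimethylocta-2,7-diene-1,6-diol
Product: 3 (3R,6E)-8-chloro-3,7-dimethylocta-1,6-dien-3-ol
Conditions: N-chlorosuccinimide, Me2S, CH2Cl2, −30 to 0 °C
Reagents that add atoms: N-chlorosuccinimide, O=C1CCC(=O)N1Cl
Why: Corey–Kim chlorination replaces the primary allylic hydroxyl by SN2 on its alkoxysulfonium salt without allylic shift; the hindered tertiary alcohol does not react.

Step 3
Reactants: 3 (3R,6E)-8-chloro-3,7-dimethylocta-1,6-dien-3-ol
Product: 4 (3R,6E)-3,7-dimethyl-8-(phenylsulfonyl)octa-1,6-dien-3-ol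
Conditions: PhSO2Na, Bu4NI (cat.), DMF, rt
Reagents that add atoms: sodium benzenesulfinate, [Na+].[O-]S(=O)c1ccccc1
Why: S-alkylation of the sulfinate by SN2 at the primary allylic chloride gives the sulfone with the E alkene kept.

Step 4
Reactants: 5 tert-butyldimethyl(prop-2-yn-1-yloxy)silane
Product: 7 methyl 4-[(tert-butyldimethylsilyl)oxy]but-2-ynoate, via lithium acetylide 6 (not isolated)
Conditions: n-BuLi, THF, −78 °C; ClCO2Me, −78 to 0 °C
Reagents that add atoms: methyl chloroformate, COC(Cl)=O
Why: Acylation of a lithium acetylide with a chloroformate is a standard route to ynoates.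

Step 5
Reactants: 7 methyl 4-[(tert-butyldimethylsilyl)oxy]but-2-ynoate; 8 5-bromo-2-methylpent-2-ene
Product: 11 methyl (2Z)-3-{[(tert-butyldimethylsilyl)oxy]methyl}-7-methylocta-2,6-dienoate, via 4-methylpent-3-enylmagnesium bromide 9 (not isolated), via 4-methylpent-3-enylcopper 10 (not isolated)
Conditions: 8, Mg, THF; CuBr·SMe2 (1 equiv), −40 °C; 7, −78 °C; NH4Cl/MeOH quench at −78 °C
Reagents that add atoms: none
Why: Syn carbocupration of the ynoate and cold protonation of the vinylcopper with retention put the new alkyl group cis to H, hence the CH2OSi group cis to the ester (Z). This is the later C5=C10 geometry with C1 trans to C6.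

Step 6
Reactants: 11 methyl (2Z)-3-{[(tert-butyldimethylsilyl)oxy]methyl}-7-methylocta-2,6-dienoate
Product: 12 (2Z)-3-{[(tert-butyldimethylsilyl)oxy]methyl}-7-methylocta-2,6-dien-1-ol
Conditions: i-Bu2AlH (2.2 equiv), CH2Cl2, −78 °C; Rochelle salt
Reagents that add atoms: none
Why: 1,2-Reduction of the enoate to the allylic alcohol; the silyl ether and the alkene geometry are not affected at −78 °C.

Step 7
Reactants: 12 (2Z)-3-{[(tert-butyldimethylsilyl)oxy]methyl}-7-methylocta-2,6-dien-1-ol
Product: 13 (2Z)-1-bromo-3-{[(tert-butyldimethylsilyl)oxy]methyl}-7-methylocta-2,6-diene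
Conditions: CBr4, PPh3, 2,6-lutidine (cat.), CH2Cl2, −20 to 0 °C; used at once
Reagents that add atoms: tetrabromomethane, BrC(Br)(Br)Br
Why: Appel bromination of a primary allylic alcohol proceeds by SN2 at low temperature with retention of the Z geometry.

Step 8
Reactants: 4 (3R,6E)-3,7-dimethyl-8-(phenylsulfonyl)octa-1,6-dien-3-ol; 13 (2Z)-1-bromo-3-{[(tert-butyldimethylsilyl)oxy]methyl}-7-methylocta-2,6-diene
Product: 15 (3R,6E,10Z)-11-{[(tert-butyldimethylsilyl)oxy]methyl}-3,7,15-trimethyl-8-(phenylsulfonyl)hexadeca-1,6,10,14-tetraen-3-ol (both C8 epimers), via dilithio sulfone 14 (not isolated)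
Conditions: 4, n-BuLi (2.1 equiv), THF, −78 °C; 13, −78 to −40 °C
Reagents that add atoms: none
Why: Biellmann-type α-alkylation of the lithiated allyl sulfone by SN2 on the primary allylic bromide forms C6–C7 with both alkene geometries kept. The new sulfone-bearing centre (labdane C7) is uncontrolled, which does not matter because it becomes sp2 in step 10.

Step 9
Reactants: 15 (3R,6E,10Z)-11-{[(tert-butyldimethylsilyl)oxy]methyl}-3,7,15-trimethyl-8-(phenylsulfonyl)hexadeca-1,6,10,14-tetraen-3-ol
Product: 16 (3R,6E,10Z)-11-{[(tert-butyldimethylsilyl)oxy]methyl}-13-[(2S)-3,3-dimethyloxiran-2-yl]-3,7-dimethyl-8-(phenylsulfonyl)trideca-1,6,10-trien-3-ol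
Conditions: L-fructose-derived Shi ketone (0.3 equiv), KHSO5 (as its triple salt), K2CO3, Bu4NHSO4, MeCN/dimethoxymethane/aq. borate buffer pH 10.5, 0 °C
Reagents that add atoms: potassium peroxymonosulfate, [K+].[O-]S(=O)(=O)OO
Why: Shi epoxidation; the dioxirane attacks the most electron-rich alkene, C3=C4, because C8=C9 is deactivated by the allylic sulfone, C5=C10 by the allylic silyl ether, and the vinyl group is monosubstituted. The enantiomer of the ketone is chosen to give the (S)-epoxide through the spiro transition state.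

Step 10
Reactants: 16 (3R,6E,10Z)-11-{[(tert-butyldimethylsilyl)oxy]methyl}-13-[(2S)-3,3-dimethyloxiran-2-yl]-3,7-dimethyl-8-(phenylsulfonyl)trideca-1,6,10-trien-3-ol
Product: 17 (13R)-20-[(tert-butyldimethylsilyl)oxy]labda-7,14-diene-3β,13-diol (5α-H, 9α-H, C20 β)
Conditions: Cp2TiCl2 (2.5 equiv), Mn dust, THF, rt (green Cp2TiCl); 16 added over 3 h to 0.01 M; aq. NaH2PO4
Reagents that add atoms: none
Why: Proposed new method: Cp2TiCl (trivalent titanium) opens the epoxide by electron transfer to the tertiary C4 radical with the titanoxy group on C3; this radical adds 6-endo-trig to C5, the tertiary C10 radical adds 6-endo-trig to C9 of the allylic sulfone, and the β-sulfonyl C8 radical expels PhSO2• (reduced by the second equivalent of Cp2TiCl), which fixes the alkene at C7=C8. The closest known reactions are the Cp2TiCl-mediated bicyclisation of 2,3-epoxypolyprenes (same initiation and the same two 6-endo closures, but ended by loss of hydrogen, mainly to the exocyclic alkene) and the addition–fragmentation (SH2') of alkyl radicals on allyl sulfones; using the latter to end the former is the new element. C5 is set in a chair transition state with the titanoxy group equatorial and the C6 chain equatorial (C1 trans to C6 in 16), giving 3β-O and 5α-H. C10 is set when ring B closes through a chair on the face that gives the trans-decalin, with C20 axial and β. C9 is set by the E geometry of C8=C9, which places C11 equatorial and β. The step needs radical formation only at C4 (one epoxide; Cp2TiCl leaves sulfone, silyl ether, alkenes and the free alcohol alone), 6-endo over 5-exo closure twice (the fully substituted proximal carbons C10 and C8 secure it), and cyclisation faster than trapping of the tertiary radicals (slow addition and high dilution secure it). A radical cascade is used because the free C13 hydroxyl would capture a C8 cation. Both C7 epimers of 16 converge on 17.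

Step 11
Reactants: 17 (13R)-20-[(tert-butyldimethylsilyl)oxy]labda-7,14-diene-3β,13-diol
Product: 18 (13R)-20-[(tert-butyldimethylsilyl)oxy]-13-hydroxylabda-7,14-dien-3-one
Conditions: Dess–Martin periodinane, NaHCO3, CH2Cl2, 0 °C to rt
Reagents that add atoms: none
Why: Dess–Martin oxidation of the only secondary alcohol; the tertiary allylic alcohol cannot be oxidised and is not transposed by this reagent.

Step 12
Reactants: 18 (13R)-20-[(tert-butyldimethylsilyl)oxy]-13-hydroxylabda-7,14-dien-3-one
Product: 20 (13R)-20-[(tert-butyldimethylsilyl)oxy]-2α,13-dihydroxylabda-7,14-dien-3-one, via dipotassium enolate 19 (not isolated)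
Conditions: KN(SiMe3)2 (2.3 equiv), THF, −78 °C; 2-(phenylsulfonyl)-3-phenyloxaziridine, −78 °C; AcOH quench at −78 °C
Reagents that add atoms: 2-(phenylsulfonyl)-3-phenyloxaziridine, O=S(=O)(c1ccccc1)N1OC1c1ccccc1
Why: Enolate hydroxylation with an N-sulfonyloxaziridine; only C2 can enolise (C4 is quaternary). The β face of C2 is blocked by the syn-axial C20 and 4β-methyl groups, so oxygen enters from the α face to give the equatorial 2α-hydroxyl, which is also the more stable epimer.

Step 13
Reactants: 20 (13R)-20-[(tert-butyldimethylsilyl)oxy]-2α,13-dihydroxylabda-7,14-dien-3-one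
Product: 21 (13R)-20-[(tert-butyldimethylsilyl)oxy]labda-7,14-diene-2α,3α,13-triol
Conditions: LiBH(s-Bu)3 (3.5 equiv), THF, −78 °C; MeOH, aq. NH4Cl
Reagents that add atoms: none
Why: Substrate-controlled ketone reduction with a bulky hydride: the axial path on the α face is closed to the tri-sec-butylborohydride by H1α and H5α, so hydride arrives along the equatorial β path and gives the axial 3α-alcohol, as bulky borohydrides do with 3-oxo-4,4-dimethyl terpenoids.

Step 14
Reactants: 21 (13R)-20-[(tert-butyldimethylsilyl)oxy]labda-7,14-diene-2α,3α,13-triol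
Product: 22 (13R)-20-[(tert-butyldimethylsilyl)oxy]-3α,13-dihydroxylabda-7,14-dien-2α-yl (2Z)-2-methylbut-2-enoate
Conditions: angelic acid, 2,4,6-trichlorobenzoyl chloride, Et3N, toluene, rt; then 21, 75 °C (no DMAP)
Reagents that add atoms: angelic acid, C/C=C(/C)C(=O)O
Why: Mixed-anhydride (Yamaguchi-type) acylation without a nucleophilic catalyst transfers the angeloyl group with the Z geometry intact. The equatorial C2 hydroxyl reacts; the axial neopentyl C3 hydroxyl and the tertiary C13 hydroxyl do not.

Step 15
Reactants: 22 (13R)-20-[(tert-butyldimethylsilyl)oxy]-3α,13-dihydroxylabda-7,14-dien-2α-yl (2Z)-2-methylbut-2-enoate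
Product: 23 (13R)-3α,13,20-trihydroxylabda-7,14-dien-2α-yl (2Z)-2-methylbut-2-enoate
Conditions: HF·pyridine, pyridine, THF, 0 °C to rt
Reagents that add atoms: none
Why: Fluoride cleavage of the primary silyl ether in a pyridine-buffered medium, which is neither basic enough to isomerise or shift the angelate nor acidic enough to ionise the tertiary allylic alcohol.

Step 16
Reactants: 23 (13R)-3α,13,20-trihydroxylabda-7,14-dien-2α-yl (2Z)-2-methylbut-2-enoate
Product: 24 (13R)-20-acetoxy-3α,13-dihydroxylabda-7,14-dien-2α-yl (2Z)-2-methylbut-2-enoate, (2R,3S,5R,9S,10S,13R), the target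
Conditions: Ac2O (1.5 equiv), pyridine, DMAP (cat.), CH2Cl2, 0 °C
Reagents that add atoms: acetic anhydride, CC(=O)OC(C)=O
Why: Acetylation of the only primary alcohol; the axial C3 hydroxyl beside the gem-dimethyl group and the tertiary C13 hydroxyl are far slower.

## Compound list

1 | (R)-(−)-linalool | C=C[C@](C)(O)CCC=C(C)C | starting material
2 | (2E,6R)-2,6-dimethylocta-2,7-diene-1,6-diol | C=C[C@](C)(O)CC/C=C(\C)CO | intermediate
3 | (3R,6E)-8-chloro-3,7-dimethylocta-1,6-dien-3-ol | C=C[C@](C)(O)CC/C=C(\C)CCl | intermediate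
4 | (3R,6E)-3,7-dimethyl-8-(phenylsulfonyl)octa-1,6-dien-3-ol | C=C[C@](C)(O)CC/C=C(\C)CS(=O)(=O)c1ccccc1 | intermediate
5 | tert-butyldimethyl(prop-2-yn-1-yloxy)silane | C#CCO[Si](C)(C)C(C)(C)C | starting material
6 | lithium acetylide of 5 | [Li]C#CCO[Si](C)(C)C(C)(C)C | intermediate (not isolated)
7 | methyl 4-[(tert-butyldimethylsilyl)oxy]but-2-ynoate | COC(=O)C#CCO[Si](C)(C)C(C)(C)C | intermediate
8 | 5-bromo-2-methylpent-2-ene | CC(C)=CCCBr | starting material
9 | 4-methylpent-3-enylmagnesium bromide | CC(C)=CCC[Mg]Br | intermediate (not isolated)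
10 | 4-methylpent-3-enylcopper (MgBr2 complex) | CC(C)=CCC[Cu] | intermediate (not isolated)
11 | methyl (2Z)-3-{[(tert-butyldimethylsilyl)oxy]methyl}-7-methylocta-2,6-dienoate | COC(=O)/C=C(/CCC=C(C)C)CO[Si](C)(C)C(C)(C)C | intermediate
12 | (2Z)-3-{[(tert-butyldimethylsilyl)oxy]methyl}-7-methylocta-2,6-dien-1-ol | OC/C=C(/CCC=C(C)C)CO[Si](C)(C)C(C)(C)C | intermediate
13 | (2Z)-1-bromo-3-{[(tert-butyldimethylsilyl)oxy]methyl}-7-methylocta-2,6-diene | BrC/C=C(/CCC=C(C)C)CO[Si](C)(C)C(C)(C)C | intermediate
14 | dilithio derivative of 4 (alkoxide and α-sulfonyl carbanion) | C=C[C@](C)(O[Li])CC/C=C(\C)C([Li])S(=O)(=O)c1ccccc1 | intermediate (not isolated)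
15 | (3R,6E,10Z)-11-{[(tert-butyldimethylsilyl)oxy]methyl}-3,7,15-trimethyl-8-(phenylsulfonyl)hexadeca-1,6,10,14-tetraen-3-ol, both C8 epimers | C=C[C@](C)(O)CC/C=C(\C)C(C/C=C(/CCC=C(C)C)CO[Si](C)(C)C(C)(C)C)S(=O)(=O)c1ccccc1 | intermediate
16 | (3R,6E,10Z)-11-{[(tert-butyldimethylsilyl)oxy]methyl}-13-[(2S)-3,3-dimethyloxiran-2-yl]-3,7-dimethyl-8-(phenylsulfonyl)trideca-1,6,10-trien-3-ol, both C8 epimers | C=C[C@](C)(O)CC/C=C(\C)C(C/C=C(/CC[C@@H]1OC1(C)C)CO[Si](C)(C)C(C)(C)C)S(=O)(=O)c1ccccc1 | intermediate
17 | (13R)-20-[(tert-butyldimethylsilyl)oxy]labda-7,14-diene-3β,13-diol | C=C[C@](C)(O)CC[C@H]1C(C)=CC[C@H]2C(C)(C)[C@@H](O)CC[C@]12CO[Si](C)(C)C(C)(C)C | intermediate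
18 | (13R)-20-[(tert-butyldimethylsilyl)oxy]-13-hydroxylabda-7,14-dien-3-one | C=C[C@](C)(O)CC[C@H]1C(C)=CC[C@H]2C(C)(C)C(=O)CC[C@]12CO[Si](C)(C)C(C)(C)C | intermediate
19 | dipotassium salt of 18 (C2=C3 enolate and C13 alkoxide) | C=C[C@](C)(O[K])CC[C@H]1C(C)=CC[C@H]2C(C)(C)C(O[K])=CC[C@]12CO[Si](C)(C)C(C)(C)C | intermediate (not isolated)
20 | (13R)-20-[(tert-butyldimethylsilyl)oxy]-2α,13-dihydroxylabda-7,14-dien-3-one | C=C[C@](C)(O)CC[C@H]1C(C)=CC[C@H]2C(C)(C)C(=O)[C@H](O)C[C@]12CO[Si](C)(C)C(C)(C)C | intermediate
21 | (13R)-20-[(tert-butyldimethylsilyl)oxy]labda-7,14-diene-2α,3α,13-triol | C=C[C@](C)(O)CC[C@H]1C(C)=CC[C@H]2C(C)(C)[C@H](O)[C@H](O)C[C@]12CO[Si](C)(C)C(C)(C)C | intermediate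
22 | (13R)-20-[(tert-butyldimethylsilyl)oxy]-3α,13-dihydroxylabda-7,14-dien-2α-yl (2Z)-2-methylbut-2-enoate | C=C[C@](C)(O)CC[C@H]1C(C)=CC[C@H]2C(C)(C)[C@H](O)[C@H](OC(=O)/C(C)=C\C)C[C@]12CO[Si](C)(C)C(C)(C)C | intermediate
23 | (13R)-3α,13,20-trihydroxylabda-7,14-dien-2α-yl (2Z)-2-methylbut-2-enoate | C=C[C@](C)(O)CC[C@H]1C(C)=CC[C@H]2C(C)(C)[C@H](O)[C@H](OC(=O)/C(C)=C\C)C[C@]12CO | intermediate
24 | (13R)-20-acetoxy-3α,13-dihydroxylabda-7,14-dien-2α-yl (2Z)-2-methylbut-2-enoate (CNP0171655.1) | C=C[C@](C)(O)CC[C@H]1C(C)=CC[C@H]2C(C)(C)[C@H](O)[C@H](OC(=O)/C(C)=C\C)C[C@]12COC(C)=O | target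

## Step count and risk

Total: 16 steps. Longest linear sequence: 13 steps (steps 4 to 16, from 5); the linalool branch joins after 3 steps.

**Step 10 (key step, proposed new method).** The cascade may stop early: the C4 or C10 radical may be reduced or lose hydrogen before the second ring closes, or the C10 radical may add too slowly to the hindered C9 terminus of the allylic sulfone. The fallback uses only known chemistry, sets out from bromide 13 and chloride 3, and returns at 17. The sulfone is moved to the other partner so that it can be removed with defined regiochemistry: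
- 13 and PhSO2Na (DMF) should give (2Z)-3-{[(tert-butyldimethylsilyl)oxy]methyl}-7-methyl-1-(phenylsulfonyl)octa-2,6-diene F1.
- Lithiated F1 (n-BuLi, THF, −78 °C) is alkylated with the lithium alkoxide of 3 to give (3R,6E,10Z)-11-{[(tert-butyldimethylsilyl)oxy]methyl}-3,7,15-trimethyl-9-(phenylsulfonyl)hexadeca-1,6,10,14-tetraen-3-ol F2.
- PdCl2(dppp)-catalysed hydride displacement with LiBHEt3 (zerovalent palladium ionises the sulfone; hydride goes to the secondary allyl terminus because the other is the fully substituted C10) gives (3R,6E,10Z)-11-{[(tert-butyldimethylsilyl)oxy]methyl}-3,7,15-trimethylhexadeca-1,6,10,14-tetraen-3-ol F3.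
- Shi epoxidation as in step 9, here with lower site selectivity because C8=C9 is no longer deactivated, gives (3R,6E,10Z)-11-{[(tert-butyldimethylsilyl)oxy]methyl}-13-[(2S)-3,3-dimethyloxiran-2-yl]-3,7-dimethyltrideca-1,6,10-trien-3-ol F4.
- The precedented Cp2TiCl bicyclisation, ended by loss of a C17 hydrogen, gives (13R)-20-[(tert-butyldimethylsilyl)oxy]labda-8(17),14-diene-3β,13-diol F5.
- Hydrogen-atom-transfer isomerisation with CoCl(salen) (trivalent cobalt; salen = N,N'-bis(3,5-di-tert-butylsalicylidene)-1,2-cyclohexanediaminate) and catalytic PhSiH3 moves the exocyclic alkene into the ring at C7=C8 and gives 17. The vinyl group has no allylic hydrogen and can only revert.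

**Step 9.** Site selectivity may be incomplete (epoxidation also at C5=C10) and enantiofacial control on a terminal isopropylidene group may be imperfect. The fallback sets out from enoate 11, where C3=C4 is the only electron-rich alkene, and returns at 16:
- Shi epoxidation of 11 gives methyl (2Z)-3-{[(tert-butyldimethylsilyl)oxy]methyl}-5-[(2S)-3,3-dimethyloxiran-2-yl]pent-2-enoate F6.
- i-Bu2AlH at −78 °C gives (2Z)-3-{[(tert-butyldimethylsilyl)oxy]methyl}-5-[(2S)-3,3-dimethyloxiran-2-yl]pent-2-en-1-ol F7.
- MsCl/Et3N, then LiBr at −40 °C, gives (2Z)-1-bromo-3-{[(tert-butyldimethylsilyl)oxy]methyl}-5-[(2S)-3,3-dimethyloxiran-2-yl]pent-2-ene F8.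
- Alkylation of dilithio sulfone 14 with F8 at −78 °C, where the allylic bromide reacts far faster than the epoxide, gives 16.

**Step 13.** Facial selectivity may be poor or reversed if the 2α-alkoxide changes the approach of the hydride, and the ketol may isomerise under the basic conditions. The fallback replaces substrate control by catalyst control, sets out from 20 and returns at 21:
- TESCl/imidazole silylates only the secondary hydroxyl and gives (13R)-20-[(tert-butyldimethylsilyl)oxy]-13-hydroxy-2α-(triethylsilyloxy)labda-7,14-dien-3-one F9.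
- CBS reduction with (S)-2-methyl-CBS-oxazaborolidine and catecholborane (toluene, −78 to −40 °C), in which the quaternary C4 is the large group so that hydride is sent to the β face, gives (13R)-20-[(tert-butyldimethylsilyl)oxy]-2α-(triethylsilyloxy)labda-7,14-diene-3α,13-diol F10.
- PPTS in MeOH at 0 °C removes the secondary triethylsilyl group in the presence of the primary tert-butyldimethylsilyl ether and gives 21.

**Step 14.** The angeloyl group may isomerise to the tigloyl group on heating with amine base, and acylation of the hindered diol may be slow. The fallback builds the Z alkene on the substrate, sets out from 21 and returns at 22: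
- 2-[Bis(2,2,2-trifluoroethoxy)phosphoryl]propanoic acid, DCC and DMAP (the acid has no alkene to isomerise) acylate the C2 hydroxyl and give (13R)-20-[(tert-butyldimethylsilyl)oxy]-3α,13-dihydroxylabda-7,14-dien-2α-yl 2-[bis(2,2,2-trifluoroethoxy)phosphoryl]propanoate F11.
- Still–Gennari olefination of F11 with acetaldehyde (KN(SiMe3)2, 18-crown-6, THF, −78 °C) gives the Z enoate 22.

## Further compounds

F1 | step 10 | (2Z)-3-{[(tert-butyldimethylsilyl)oxy]methyl}-7-methyl-1-(phenylsulfonyl)octa-2,6-diene | O=S(=O)(C/C=C(/CCC=C(C)C)CO[Si](C)(C)C(C)(C)C)c1ccccc1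
F2 | step 10 | (3R,6E,10Z)-11-{[(tert-butyldimethylsilyl)oxy]methyl}-3,7,15-trimethyl-9-(phenylsulfonyl)hexadeca-1,6,10,14-tetraen-3-ol | C=C[C@](C)(O)CC/C=C(\C)CC(/C=C(/CCC=C(C)C)CO[Si](C)(C)C(C)(C)C)S(=O)(=O)c1ccccc1
F3 | step 10 | (3R,6E,10Z)-11-{[(tert-butyldimethylsilyl)oxy]methyl}-3,7,15-trimethylhexadeca-1,6,10,14-tetraen-3-ol | C=C[C@](C)(O)CC/C=C(\C)CC/C=C(/CCC=C(C)C)CO[Si](C)(C)C(C)(C)C
F4 | step 10 | (3R,6E,10Z)-11-{[(tert-butyldimethylsilyl)oxy]methyl}-13-[(2S)-3,3-dimethyloxiran-2-yl]-3,7-dimethyltrideca-1,6,10-trien-3-ol | C=C[C@](C)(O)CC/C=C(\C)CC/C=C(/CC[C@@H]1OC1(C)C)CO[Si](C)(C)C(C)(C)C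
F5 | step 10 | (13R)-20-[(tert-butyldimethylsilyl)oxy]labda-8(17),14-diene-3β,13-diol | C=C[C@](C)(O)CC[C@H]1C(=C)CC[C@H]2C(C)(C)[C@@H](O)CC[C@]12CO[Si](C)(C)C(C)(C)C
F6 | step 9 | methyl (2Z)-3-{[(tert-butyldimethylsilyl)oxy]methyl}-5-[(2S)-3,3-dimethyloxiran-2-yl]pent-2-enoate | COC(=O)/C=C(/CC[C@@H]1OC1(C)C)CO[Si](C)(C)C(C)(C)C
F7 | step 9 | (2Z)-3-{[(tert-butyldimethylsilyl)oxy]methyl}-5-[(2S)-3,3-dimethyloxiran-2-yl]pent-2-en-1-ol | OC/C=C(/CC[C@@H]1OC1(C)C)CO[Si](C)(C)C(C)(C)C
F8 | step 9 | (2Z)-1-bromo-3-{[(tert-butyldimethylsilyl)oxy]methyl}-5-[(2S)-3,3-dimethyloxiran-2-yl]pent-2-ene | BrC/C=C(/CC[C@@H]1OC1(C)C)CO[Si](C)(C)C(C)(C)C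
F9 | step 13 | (13R)-20-[(tert-butyldimethylsilyl)oxy]-13-hydroxy-2α-(triethylsilyloxy)labda-7,14-dien-3-one | C=C[C@](C)(O)CC[C@H]1C(C)=CC[C@H]2C(C)(C)C(=O)[C@H](O[Si](CC)(CC)CC)C[C@]12CO[Si](C)(C)C(C)(C)C
F10 | step 13 | (13R)-20-[(tert-butyldimethylsilyl)oxy]-2α-(triethylsilyloxy)labda-7,14-diene-3α,13-diol | C=C[C@](C)(O)CC[C@H]1C(C)=CC[C@H]2C(C)(C)[C@H](O)[C@H](O[Si](CC)(CC)CC)C[C@]12CO[Si](C)(C)C(C)(C)C
F11 | step 14 | (13R)-20-[(tert-butyldimethylsilyl)oxy]-3α,13-dihydroxylabda-7,14-dien-2α-yl 2-[bis(2,2,2-trifluoroethoxy)phosphoryl]propanoate | C=C[C@](C)(O)CC[C@H]1C(C)=CC[C@H]2C(C)(C)[C@H](O)[C@H](OC(=O)C(C)P(=O)(OCC(F)(F)F)OCC(F)(F)F)C[C@]12CO[Si](C)(C)C(C)(C)C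
A1 | alternative 1 | 8a-[(benzyloxy)methyl]-3,4,8,8a-tetrahydronaphthalene-1,6(2H,7H)-dione, enantiomer with the angular group as in the target | O=C1C=C2CCCC(=O)[C@@]2(COCc3ccccc3)CC1
A2 | alternative 2 | (3R,6E)-3,7-dimethylnona-1,6,8-trien-3-ol | C=C[C@](C)(O)CC/C=C(\C)C=C
A3 | alternative 2 | cis-acetonide of 4,5-dihydroxy-3,3-dimethylcyclohex-1-ene-1-carbaldehyde with the C2/C3 configuration of the target | O=CC1=CC(C)(C)[C@@H]2OC(C)(C)O[C@@H]2C1
A4 | alternative 3 | (2Z,6E,10R)-2-{2-[(2S)-3,3-dimethyloxiran-2-yl]ethyl}-10-hydroxy-6,10-dimethyldodeca-2,6,11-trien-1-yl acetate | C=C[C@](C)(O)CC/C=C(\C)CC/C=C(/CC[C@@H]1OC1(C)C)COC(C)=O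
A5 | alternative 3 | 20-acetoxy-8α,13-epoxylabd-14-en-3β-ol (manoyl-oxide type) | C=C[C@@]1(C)CC[C@H]2[C@](C)(O1)CC[C@H]3C(C)(C)[C@@H](O)CC[C@]23COC(C)=O
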